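## Retrosynthetic overview

1. Target 16 ⇐ pentabenzyl ether 15 (BCl3/C6HMe5) ⇐ aryl bromide 13 + 2-methoxy-4-vinylphenol 14 (Heck reaction, E-alkene).
2. 13 ⇐ (S)-ketone 11 by C=O reduction and acid closure of the O1–C2 bond. The dihydrofuran is the only ring made (all four benzene rings are bought), and C2 ends trans to C3.
3. Key bond C2–C3: 11 ⇐ aldehyde 9 used as an acyl anion (carbene-bound Breslow intermediate) + o-quinone methide 10. A chiral triazolylidene sets C3.
4. 10 ⇐ sulfone 8 ⇐ benzhydrol 7 ⇐ aryl Grignard 6 (from 5) + salicylaldehyde 4 ⇐ 4-bromo-2,6-difluorobenzaldehyde 1 (two SNAr reactions).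

The sense of induction in step 4 is set by the enantiomer of the triazolium salt (both are sold); the configuration found at C3 settles the choice. Compounds 1, 5, 9 and 14 are bought.

## Route

Step 1
Reactants: 1 4-bromo-2,6-difluorobenzaldehyde
Product: 4 2-(benzyloxy)-4-bromo-6-hydroxybenzaldehyde, via fluoro benzyl ether 2 (not isolated), via sulfonylethyl ether 3 (not isolated)
Conditions: BnOH (1.0 equiv), NaH (1.05 equiv), DMF, 0 °C; then MeSO2CH2CH2OH (1.5 equiv), NaH (3 equiv), 0 °C → rt; aq. HCl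
Reagents that add atoms: benzyl alcohol (OCc1ccccc1); 2-(methylsulfonyl)ethanol (CS(=O)(=O)CCO)
Why: Two SNAr reactions activated by the ortho formyl group: the first alkoxy group slows the ring enough to stop benzyloxide at mono-substitution, then the sulfonylethoxide displaces the second fluoride and loses methyl vinyl sulfone by E1cB to unveil the phenol.

Step 2
Reactants: 4 2-(benzyloxy)-4-bromo-6-hydroxybenzaldehyde; 5 1,3-bis(benzyloxy)-5-bromobenzene
Product: 7 rac-3-(benzyloxy)-2-{[3,5-bis(benzyloxy)phenyl](hydroxy)methyl}-5-bromophenol, via aryl Grignard reagent 6 (not isolated)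
Conditions: 5 (2.2 equiv), Mg, THF, 50 °C; then 4, THF, 0 °C → rt; H2O
Reagents that add atoms: none
Why: Grignard 1,2-addition to a salicylaldehyde: the first equivalent forms the magnesium phenoxide and the second adds to the aldehyde; the new carbinol centre is racemic and is erased in step 4.

Step 3
Reactants: 7 rac-3-(benzyloxy)-2-{[3,5-bis(benzyloxy)phenyl](hydroxy)methyl}-5-bromophenol
Product: 8 rac-3-(benzyloxy)-2-{[3,5-bis(benzyloxy)phenyl](4-methylbenzenesulfonyl)methyl}-5-bromophenol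
Conditions: TolSO2Na (2 equiv), HCO2H, THF–H2O, rt
Reagents that add atoms: sodium 4-methylbenzenesulfinate ([Na+].[O-]S(=O)c1ccc(C)cc1)
Why: Acid-promoted SN1 substitution: the ortho-oxygenated benzhydrol ionises and sulfinate captures the cation at sulfur, giving a bench-stable o-quinone methide precursor.

Step 4
Reactants: 8 rac-3-(benzyloxy)-2-{[3,5-bis(benzyloxy)phenyl](4-methylbenzenesulfonyl)methyl}-5-bromophenol; 9 3,4-bis(benzyloxy)benzaldehyde
Product: 11 (2S)-2-[2-(benzyloxy)-4-bromo-6-hydroxyphenyl]-1-[3,4-bis(benzyloxy)phenyl]-2-[3,5-bis(benzyloxy)phenyl]ethan-1-one, via o-quinone methide 10 (not isolated)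
Conditions: 9 (2 equiv), cis-2-(pentafluorophenyl)-5a,10b-dihydro-4H,6H-indeno[2,1-b][1,2,4]triazolo[4,3-d][1,4]oxazin-2-ium tetrafluoroborate (20 mol %, whichever enantiomer gives the S ketone), Cs2CO3 (1.3 equiv), 4 Å MS, CH2Cl2, −20 → 0 °C; pH 7 buffer
Reagents that add atoms: none
Why: Proposed new method: base expels sulfinate from 8 reversibly, so o-quinone methide 10 is released slowly, while the triazolylidene turns aldehyde 9 into a nucleophilic Breslow intermediate (acyl anion equivalent) that adds to the exocyclic methide carbon, joining two natively electrophilic carbons, and rearomatisation with carbene release gives the α,α-diaryl ketone; the aminoindane wall shields one face of the enaminol and an enol O–H···O=C hydrogen bond orients the quinone methide, which fixes C3, and the product phenoxide disfavours enolisation and so holds the configuration; closest known reactions are the thiazolium-mediated acylation of o-quinone methides to racemic α-aryl ketones, the carbene-catalysed 1,6-hydroacylation of p-quinone methides and enantioselective intermolecular Stetter reactions with this triazolium family.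

Step 5
Reactants: 11 (2S)-2-[2-(benzyloxy)-4-bromo-6-hydroxyphenyl]-1-[3,4-bis(benzyloxy)phenyl]-2-[3,5-bis(benzyloxy)phenyl]ethan-1-one
Product: 13 (2S,3S)-4-(benzyloxy)-2-[3,4-bis(benzyloxy)phenyl]-3-[3,5-bis(benzyloxy)phenyl]-6-bromo-2,3-dihydro-1-benzofuran, via carbinol 12 (not isolated)
Conditions: NaBH4, THF–MeOH, −20 °C; aq. NH4Cl; then crude carbinol, p-TsOH·H2O (10 mol %), CH2Cl2, 0 °C
Reagents that add atoms: none
Why: Hydride reduction leaves C3 untouched, and acid-catalysed SN1 cyclodehydration through the 4-benzyloxybenzylic cation (intramolecular O-capture) sets C2 trans to the fixed C3 under thermodynamic control, so both carbinol epimers converge on (2S,3S).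

Step 6
Reactants: 13 (2S,3S)-4-(benzyloxy)-2-[3,4-bis(benzyloxy)phenyl]-3-[3,5-bis(benzyloxy)phenyl]-6-bromo-2,3-dihydro-1-benzofuran; 14 2-methoxy-4-vinylphenol
Product: 15 4-[(E)-2-{(2S,3S)-4-(benzyloxy)-2-[3,4-bis(benzyloxy)phenyl]-3-[3,5-bis(benzyloxy)phenyl]-2,3-dihydro-1-benzofuran-6-yl}ethenyl]-2-methoxyphenol
Conditions: 14 (2 equiv), Pd(OAc)2 (5 mol %), P(o-tol)3 (12 mol %), NaOAc (2 equiv), BHT (cat.), DMA, 110 °C
Reagents that add atoms: none
Why: Mizoroki–Heck reaction: syn-carbopalladation at the terminal alkene carbon and syn-β-hydride elimination give the E-stilbene; the free phenol is tolerated and the stereocentres are not involved.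

Step 7
Reactants: 15 4-[(E)-2-{(2S,3S)-4-(benzyloxy)-2-[3,4-bis(benzyloxy)phenyl]-3-[3,5-bis(benzyloxy)phenyl]-2,3-dihydro-1-benzofuran-6-yl}ethenyl]-2-methoxyphenol
Product: 16 (2S,3S)-2-(3,4-dihydroxyphenyl)-3-(3,5-dihydroxyphenyl)-6-[(E)-2-(4-hydroxy-3-methoxyphenyl)ethenyl]-2,3-dihydro-1-benzofuran-4-ol
Conditions: BCl3 (12 equiv), C6HMe5 (15 equiv), CH2Cl2, −78 °C; then H2O
Reagents that add atoms: none
Why: Lewis-acid ether cleavage: BCl3 removes the five aryl benzyl ethers at −78 °C while pentamethylbenzene traps the benzyl cations, and the aryl methyl ether, the stilbene and both stereocentres survive at this temperature.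

## Compound list

1 | 4-bromo-2,6-difluorobenzaldehyde | O=Cc1c(F)cc(Br)cc1F | starting material
2 | 2-(benzyloxy)-4-bromo-6-fluorobenzaldehyde | O=Cc1c(F)cc(Br)cc1OCc1ccccc1 | intermediate
3 | 2-(benzyloxy)-4-bromo-6-[2-(methanesulfonyl)ethoxy]benzaldehyde | O=Cc1c(OCCS(C)(=O)=O)cc(Br)cc1OCc1ccccc1 | intermediate
4 | 2-(benzyloxy)-4-bromo-6-hydroxybenzaldehyde | O=Cc1c(O)cc(Br)cc1OCc1ccccc1 | intermediate
5 | 1,3-bis(benzyloxy)-5-bromobenzene | Brc1cc(OCc2ccccc2)cc(OCc2ccccc2)c1 | starting material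
6 | [3,5-bis(benzyloxy)phenyl]magnesium bromide | Br[Mg]c1cc(OCc2ccccc2)cc(OCc2ccccc2)c1 | intermediate
7 | rac-3-(benzyloxy)-2-{[3,5-bis(benzyloxy)phenyl](hydroxy)methyl}-5-bromophenol | OC(c1cc(OCc2ccccc2)cc(OCc2ccccc2)c1)c1c(O)cc(Br)cc1OCc1ccccc1 | intermediate
8 | rac-3-(benzyloxy)-2-{[3,5-bis(benzyloxy)phenyl](4-methylbenzenesulfonyl)methyl}-5-bromophenol | Cc1ccc(cc1)S(=O)(=O)C(c1cc(OCc2ccccc2)cc(OCc2ccccc2)c1)c1c(O)cc(Br)cc1OCc1ccccc1 | intermediate
9 | 3,4-bis(benzyloxy)benzaldehyde | O=Cc1ccc(OCc2ccccc2)c(OCc2ccccc2)c1 | starting material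
10 | 5-(benzyloxy)-6-{[3,5-bis(benzyloxy)phenyl]methylidene}-3-bromocyclohexa-2,4-dien-1-one (o-quinone methide, alkene geometry not defined) | O=C1C=C(Br)C=C(OCc2ccccc2)C1=Cc1cc(OCc2ccccc2)cc(OCc2ccccc2)c1 | intermediate
11 | (2S)-2-[2-(benzyloxy)-4-bromo-6-hydroxyphenyl]-1-[3,4-bis(benzyloxy)phenyl]-2-[3,5-bis(benzyloxy)phenyl]ethan-1-one | O=C(c1ccc(OCc2ccccc2)c(OCc2ccccc2)c1)[C@@H](c1cc(OCc2ccccc2)cc(OCc2ccccc2)c1)c1c(O)cc(Br)cc1OCc1ccccc1 | intermediate
12 | (2S)-2-[2-(benzyloxy)-4-bromo-6-hydroxyphenyl]-1-[3,4-bis(benzyloxy)phenyl]-2-[3,5-bis(benzyloxy)phenyl]ethan-1-ol (both C1 epimers) | OC(c1ccc(OCc2ccccc2)c(OCc2ccccc2)c1)[C@@H](c1cc(OCc2ccccc2)cc(OCc2ccccc2)c1)c1c(O)cc(Br)cc1OCc1ccccc1 | intermediate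
13 | (2S,3S)-4-(benzyloxy)-2-[3,4-bis(benzyloxy)phenyl]-3-[3,5-bis(benzyloxy)phenyl]-6-bromo-2,3-dihydro-1-benzofuran (trans) | Brc1cc(OCc2ccccc2)c2c(c1)O[C@H](c1ccc(OCc3ccccc3)c(OCc3ccccc3)c1)[C@H]2c1cc(OCc2ccccc2)cc(OCc2ccccc2)c1 | intermediate
14 | 2-methoxy-4-vinylphenol (4-ethenyl-2-methoxyphenol) | COc1cc(C=C)ccc1O | starting material
15 | 4-[(E)-2-{(2S,3S)-4-(benzyloxy)-2-[3,4-bis(benzyloxy)phenyl]-3-[3,5-bis(benzyloxy)phenyl]-2,3-dihydro-1-benzofuran-6-yl}ethenyl]-2-methoxyphenol | COc1cc(/C=C/c2cc(OCc3ccccc3)c3c(c2)O[C@H](c2ccc(OCc4ccccc4)c(OCc4ccccc4)c2)[C@H]3c2cc(OCc3ccccc3)cc(OCc3ccccc3)c2)ccc1O | intermediate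
16 | (2S,3S)-2-(3,4-dihydroxyphenyl)-3-(3,5-dihydroxyphenyl)-6-[(E)-2-(4-hydroxy-3-methoxyphenyl)ethenyl]-2,3-dihydro-1-benzofuran-4-ol (trans) | COc1cc(/C=C/c2cc(O)c3c(c2)O[C@H](c2ccc(O)c(O)c2)[C@H]3c2cc(O)cc(O)c2)ccc1O | target

## Step count and risks

Total steps: 7. Longest linear sequence: 7 (steps 1 to 7; compounds 5, 9 and 14 are bought).

**Step 4 (most likely to fail).** The enantioselective acyl anion addition is new, and the α,α-diaryl ketone may not hold its configuration. The fallback sets out from 8 (with 9) and comes back at 13. Sulfone 8 and aldehyde 9 are coupled without asymmetric induction, using 3-benzyl-5-(2-hydroxyethyl)-4-methylthiazolium chloride and Cs2CO3, to give rac-2-[2-(benzyloxy)-4-bromo-6-hydroxyphenyl]-1-[3,4-bis(benzyloxy)phenyl]-2-[3,5-bis(benzyloxy)phenyl]ethan-1-one F2. The lability of its α-centre is then used in a dynamic kinetic resolution by asymmetric transfer hydrogenation with RuCl[(S,S)-TsDPEN](p-cymene) in HCO2H/Et3N at 40 °C. The ketone epimerises through its enol faster than it is reduced, and the Felkin-matched enantiomer is expected to give (1S,2S)-2-[2-(benzyloxy)-4-bromo-6-hydroxyphenyl]-1-[3,4-bis(benzyloxy)phenyl]-2-[3,5-bis(benzyloxy)phenyl]ethan-1-ol F3, a single stereoisomer of 12. If C2 came out R, the (R,R) catalyst would be used; C1 is erased afterwards in either case. F3 is closed with catalytic p-TsOH as in step 5 to give 13.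

**Step 1.** The hydroxide-surrogate SNAr runs next to a free aldehyde and on a ring already deactivated by one alkoxy group. The fallback sets out from 1 and comes back at 4. Both fluorides are displaced with benzyl alcohol (2.2 equiv) and NaH in DMF to give 2,6-bis(benzyloxy)-4-bromobenzaldehyde F1. One benzyl group is then removed with BCl3 (1.05 equiv) in CH2Cl2 at −78 °C: boron chelated between the aldehyde oxygen and one ortho ether cleaves that ether only, and the resulting aryloxyboron chelate protects the second, giving 4.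

**Step 7.** BCl3 could open the dihydrofuran at its doubly activated benzylic C2–O1 bond or damage the electron-rich stilbene. The fallback sets out from 13 and comes back at 16, and replaces the Lewis acid by hydrogenolysis carried out before the alkene exists. Bromide 13 is borylated (B2pin2, Pd(dppf)Cl2, KOAc, dioxane, 90 °C) to 2-{(2S,3S)-4-(benzyloxy)-2-[3,4-bis(benzyloxy)phenyl]-3-[3,5-bis(benzyloxy)phenyl]-2,3-dihydro-1-benzofuran-6-yl}-4,4,5,5-tetramethyl-1,3,2-dioxaborolane F4. With no halide or alkene present, the five benzyl ethers are removed by H2 over Pd/C in EtOAc–MeOH, giving (2S,3S)-2-(3,4-dihydroxyphenyl)-3-(3,5-dihydroxyphenyl)-6-(4,4,5,5-tetramethyl-1,3,2-dioxaborolan-2-yl)-2,3-dihydro-1-benzofuran-4-ol F5. The alkenyl partner 4-[(E)-2-bromoethenyl]-2-methoxyphenol F6 is made from commercial ferulic acid by bromodecarboxylation (N-bromosuccinimide, catalytic LiOAc, MeCN–H2O). Suzuki–Miyaura coupling of F5 with F6 (Pd(PPh3)4, K3PO4, degassed dioxane–H2O, 60 °C) proceeds with retention of alkene geometry and gives 16.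

Further compounds

F1 | step 1 | 2,6-bis(benzyloxy)-4-bromobenzaldehyde | O=Cc1c(OCc2ccccc2)cc(Br)cc1OCc1ccccc1
F2 | step 4 | rac-2-[2-(benzyloxy)-4-bromo-6-hydroxyphenyl]-1-[3,4-bis(benzyloxy)phenyl]-2-[3,5-bis(benzyloxy)phenyl]ethan-1-one | O=C(c1ccc(OCc2ccccc2)c(OCc2ccccc2)c1)C(c1cc(OCc2ccccc2)cc(OCc2ccccc2)c1)c1c(O)cc(Br)cc1OCc1ccccc1
F3 | step 4 | (1S,2S)-2-[2-(benzyloxy)-4-bromo-6-hydroxyphenyl]-1-[3,4-bis(benzyloxy)phenyl]-2-[3,5-bis(benzyloxy)phenyl]ethan-1-ol | O[C@H](c1ccc(OCc2ccccc2)c(OCc2ccccc2)c1)[C@@H](c1cc(OCc2ccccc2)cc(OCc2ccccc2)c1)c1c(O)cc(Br)cc1OCc1ccccc1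
F4 | step 7 | 2-{(2S,3S)-4-(benzyloxy)-2-[3,4-bis(benzyloxy)phenyl]-3-[3,5-bis(benzyloxy)phenyl]-2,3-dihydro-1-benzofuran-6-yl}-4,4,5,5-tetramethyl-1,3,2-dioxaborolane | CC1(C)OB(OC1(C)C)c1cc(OCc2ccccc2)c2c(c1)O[C@H](c1ccc(OCc3ccccc3)c(OCc3ccccc3)c1)[C@H]2c1cc(OCc2ccccc2)cc(OCc2ccccc2)c1
F5 | step 7 | (2S,3S)-2-(3,4-dihydroxyphenyl)-3-(3,5-dihydroxyphenyl)-6-(4,4,5,5-tetramethyl-1,3,2-dioxaborolan-2-yl)-2,3-dihydro-1-benzofuran-4-ol | CC1(C)OB(OC1(C)C)c1cc(O)c2c(c1)O[C@H](c1ccc(O)c(O)c1)[C@H]2c1cc(O)cc(O)c1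
F6 | step 7 | 4-[(E)-2-bromoethenyl]-2-methoxyphenol | COc1cc(/C=C/Br)ccc1O
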